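The target is cut at C5–C11 and C4–C10: the cyclobutane C4–C5–C11–C10, fused into the six-membered ring C1–C2–C3–C4–C10–C11, has C5 between the two ring-fusion CH atoms and opposite the quaternary C10, the pattern left when a ketene (C5 carbonyl carbon, C4 α-carbon) adds across a C10=C11 alkene. One intramolecular vinylketene–alkene (2+2) cycloaddition therefore closes both rings and sets C4, C10 and C11. Its precursor is an E,E geranic-type dienoyl chloride whose C10 carries the C9–C6 chain (C9 silyl ether, C7 ketone, C6 benzoate as latent enolate) and whose C1 carries a silyl ether that fixes the alkene face and later becomes the enone carbonyl.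

Key step: step 11

Atom labels (target): C1 enone carbonyl carbon; C2 enone CH; C3 methyl-bearing alkene carbon; C4 and C11 the cyclobutane CH atoms shared with the six-membered ring (C4 next to C3, C11 next to C1); C5 the cyclobutane CH bonded to C6; C6 CMe2; C7 carbinol carbon with the epoxy ester; C8 CH2; C9 carbinol carbon with the angelate; C10 quaternary cyclobutane carbon (methyl, C9). Target descriptors in these labels: C4 R, C5 S, C7 R, C9 R, C10 R, C11 R.

Remark on the structure: the C7 ester is (2S,3R)-2,3-dimethyloxirane-2-carboxylate, whose two ring methyl groups are cis. It is the epoxide of the E (tiglic) acid, so it is made from (2E)-2-methylbut-2-en-1-ol; only the C9 ester is the Z (angelic) ester.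

Remarks on the precursor design (carbon skeleton and the two bonds formed are unchanged):
- A C9 stereocentre alone steers the alkene face weakly, because the alkene substituent cis to C9 is hydrogen. C1 is cis to the C10 methyl group, so a C1 silyloxy stereocentre is held by allylic 1,3-strain and, being in the tether, decides the face. The same oxygen becomes the C1 carbonyl, so no allylic C–H oxidation is needed.
- A C6 benzoate makes C6 a regiodefined latent enolate (SmI2), which avoids α-bromination next to alkenes.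

Assumption: the (S,S) bis(phosphoramide) is taken as the antipode that gives Si-face attack at C1; if the sense proves opposite, the mirror-image reagent is used.

Step 1
Reactants: 1 2,2-dimethoxyacetaldehyde; 2 2-(triphenyl-λ5-phosphanylidene)propanal
Product: 3 (2E)-4,4-dimethoxy-2-methylbut-2-enal
Conditions: toluene, 60 °C (1 extracted from its commercial aqueous solution and dried)
Reagents that add atoms: none
Why: Wittig olefination with a stabilised formyl ylide gives the E enal, and the unhindered aldehyde 1 reacts far faster than the α-branched conjugated aldehyde of the product, so a single olefination is expected.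

Step 2
Reactants: 4 3-hydroxy-3-methylbutan-2-one
Product: 5 2-methyl-3-oxobutan-2-yl benzoate
Conditions: BzCl, Et3N, 4-(dimethylamino)pyridine (0.2 equiv), CH2Cl2, 40 °C
Reagents that add atoms: benzoyl chloride, O=C(Cl)c1ccccc1
Why: Nucleophile-catalysed acylation esterifies the tertiary α-ketol, and the benzoate later serves as the leaving group that releases an enolate at C6.

Step 3
Reactants: 5 2-methyl-3-oxobutan-2-yl benzoate; 3 (2E)-4,4-dimethoxy-2-methylbut-2-enal
Product: 6 (5R,6E)-5-hydroxy-8,8-dimethoxy-2,6-dimethyl-3-oxooct-6-en-2-yl benzoate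
Conditions: Ipc2BCl [(C10H17)2BCl] in the antipode that gives Re-face attack at C9, Et3N, Et2O, 0 °C; then 3, −78 → −20 °C; H2O2, pH 7 buffer, MeOH, 0 °C
Reagents that add atoms: none
Why: Boron-mediated aldol reaction of a methyl ketone: 5 can enolise only at its methyl group, and the isopinocampheyl ligands direct addition to the Re face of the enal, which sets C9 as R (any minor enantiomer becomes a separable diastereomer after step 7).

Step 4
Reactants: 6 (5R,6E)-5-hydroxy-8,8-dimethoxy-2,6-dimethyl-3-oxooct-6-en-2-yl benzoate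
Product: 7 (5R,6E)-5-[(tert-butyldimethylsilyl)oxy]-8,8-dimethoxy-2,6-dimethyl-3-oxooct-6-en-2-yl benzoate
Conditions: TBSCl, imidazole, DMF, rt
Reagents that add atoms: tert-butyldimethylsilyl chloride, CC(C)(C)[Si](C)(C)Cl
Why: Silylation of the secondary allylic alcohol with the silyl chloride (no silyl triflate) leaves the dimethyl acetal untouched.

Step 5
Reactants: 7 (5R,6E)-5-[(tert-butyldimethylsilyl)oxy]-8,8-dimethoxy-2,6-dimethyl-3-oxooct-6-en-2-yl benzoate
Product: 8 (5R,6E)-5-[(tert-butyldimethylsilyl)oxy]-2,6-dimethyl-3,8-dioxooct-6-en-2-yl benzoate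
Conditions: pyridinium p-toluenesulfonate (0.1 equiv), acetone/H2O 10:1, rt
Reagents that add atoms: water, O
Why: Acid-catalysed hydrolysis of the allylic dimethyl acetal is much faster than cleavage of the secondary TBS ether, and the conjugated enal keeps its E geometry.

Step 6
Reactants: 9 methyl 3-methylbut-2-enoate
Product: 10 tert-butyl[(1-methoxy-3-methylbuta-1,3-dien-1-yl)oxy]dimethylsilane
Conditions: LiN(iPr)2, THF, −78 °C; TBSCl, N,N'-dimethylpropyleneurea, −78 °C → rt
Reagents that add atoms: tert-butyldimethylsilyl chloride, CC(C)(C)[Si](C)(C)Cl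
Why: Kinetic γ-deprotonation of the enoate gives the cross-conjugated dienolate, which is silylated on oxygen (silyl dienol ether formation).

Step 7
Reactants: 8 (5R,6E)-5-[(tert-butyldimethylsilyl)oxy]-2,6-dimethyl-3,8-dioxooct-6-en-2-yl benzoate; 10 tert-butyl[(1-methoxy-3-methylbuta-1,3-dien-1-yl)oxy]dimethylsilane
Product: 11 methyl (2E,5S,6E,8R)-11-(benzoyloxy)-8-[(tert-butyldimethylsilyl)oxy]-5-hydroxy-3,7,11-trimethyl-10-oxododeca-2,6-dienoate
Conditions: SiCl4 (1.1 equiv), (S,S)-bis(phosphoramide) C51H52N6O2P2 (5 mol%; two N,N'-dimethyl-1,1'-binaphthyl-2,2'-diamine phosphoramide units joined through their N-methyl nitrogens by a pentane-1,5-diyl chain), iPr2NEt (0.1 equiv), CH2Cl2, −78 °C; aq. NaHCO3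
Reagents that add atoms: none
Why: Vinylogous Mukaiyama aldol reaction under Lewis-base-activated SiCl4: only the aldehyde is activated, the dienol ether reacts at its γ-carbon to give the E enoate, and the chiral phosphoramide directs attack to the Si face, which sets C1 as S.

Step 8
Reactants: 11 methyl (2E,5S,6E,8R)-11-(benzoyloxy)-8-[(tert-butyldimethylsilyl)oxy]-5-hydroxy-3,7,11-trimethyl-10-oxododeca-2,6-dienoate
Product: 12 methyl (2E,5S,6E,8R)-11-(benzoyloxy)-8-[(tert-butyldimethylsilyl)oxy]-3,7,11-trimethyl-10-oxo-5-[(triethylsilyl)oxy]dodeca-2,6-dienoate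
Conditions: TESCl, imidazole, DMF, 0 °C
Reagents that add atoms: chlorotriethylsilane, CC[Si](CC)(CC)Cl
Why: Silylation of the only free hydroxyl gives a C1 triethylsilyl ether that can later be removed in the presence of the C9 TBS ether.

Step 9
Reactants: 12 methyl (2E,5S,6E,8R)-11-(benzoyloxy)-8-[(tert-butyldimethylsilyl)oxy]-3,7,11-trimethyl-10-oxo-5-[(triethylsilyl)oxy]dodeca-2,6-dienoate
Product: 13 (2E,5S,6E,8R)-11-(benzoyloxy)-8-[(tert-butyldimethylsilyl)oxy]-3,7,11-trimethyl-10-oxo-5-[(triethylsilyl)oxy]dodeca-2,6-dienoic acid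
Conditions: Me3SnOH (5 equiv), 1,2-dichloroethane, 80 °C; cold 0.05 M HCl wash
Reagents that add atoms: trimethyltin hydroxide, C[Sn](C)(C)O
Why: Me3SnOH cleaves the methyl ester under nearly neutral conditions, which spares the hindered tertiary benzoate, both silyl ethers and the base-sensitive β-silyloxy ketone.

Step 10
Reactants: 13 (2E,5S,6E,8R)-11-(benzoyloxy)-8-[(tert-butyldimethylsilyl)oxy]-3,7,11-trimethyl-10-oxo-5-[(triethylsilyl)oxy]dodeca-2,6-dienoic acid
Product: 14 (2E,5S,6E,8R)-11-(benzoyloxy)-8-[(tert-butyldimethylsilyl)oxy]-3,7,11-trimethyl-10-oxo-5-[(triethylsilyl)oxy]dodeca-2,6-dienoyl chloride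
Conditions: 1-chloro-N,N,2-trimethylprop-1-en-1-amine (1.2 equiv), CH2Cl2, 0 °C → rt; volatiles removed, crude used at once
Reagents that add atoms: 1-chloro-N,N,2-trimethylprop-1-en-1-amine, CC(C)=C(Cl)N(C)C
Why: The α-chloroenamine converts the acid into its chloride without releasing HCl, so the silyl ethers survive (neutral acid chloride formation).

Step 11
Reactants: 14 (2E,5S,6E,8R)-11-(benzoyloxy)-8-[(tert-butyldimethylsilyl)oxy]-3,7,11-trimethyl-10-oxo-5-[(triethylsilyl)oxy]dodeca-2,6-dienoyl chloride
Product: 16 2-methylidenebicyclo[3.1.1]heptan-6-one cycloadduct (C1 triethylsilyloxy; C10 carrying methyl plus the C9–C6 chain), via vinylketene 15 (not isolated)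
Conditions: Et3N (10 equiv), toluene, 110 °C, slow addition of 14 (syringe pump, final 5 mM)
Reagents that add atoms: none
Why: Et3N removes HCl from 14 with loss of a proton from the C3 methyl group (cis to the acyl group in the 2E isomer) to give vinylketene 15, whose ketene carbon C5 bonds to C11 while positive charge develops at the tertiary C10 and collapses onto the α-carbon C4 in an asynchronous thermal ketene–alkene (2+2) cycloaddition. The closest known reaction type is the amine-induced intramolecular vinylketene cycloaddition of geranic-type acid chlorides to 7,7-disubstituted 2-methylidenebicyclo[3.1.1]heptan-6-ones. The three-atom tether C3–C2–C1 permits only the crossed orientation, so the cyclobutanone (C5–C11 bonding, then closure of C4–C10) and the six-membered ring C4–C3–C2–C1–C11–C10 (closed as the bridging ring by the same two bonds) form together. C10 and C11 are set by suprafacial addition to the E alkene (methyl on the side of C1, C9 on the far side) and C4 by the bridging, which allows only one ring fusion. The alkene face is set by C1: allylic 1,3-strain with the cis C10 methyl keeps the C1 hydrogen in the alkene plane, the tether carbon C2 must sit on the ketene face, and the triethylsilyloxy group therefore points away and ends next to the C5 bridge, whereas attack on the other face would force it against the C10 methyl. The step needs this face selectivity (against the smaller opposing bias expected from the C9 silyloxy group) and reaction at the only nucleophilic alkene; both are built into 14, and high dilution suppresses ketene dimerisation.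

Step 12
Reactants: 16 2-methylidenebicyclo[3.1.1]heptan-6-one cycloadduct
Product: 18 tricyclic β-hydroxy ketone (C5–OH; C7 ketone), via samarium enolate 17 (not isolated)
Conditions: SmI2 (2.5 equiv), THF, −78 → −30 °C; aq. NH4Cl
Reagents that add atoms: none
Why: SmI2 cleaves the α-benzoyloxy ketone by two-electron reduction to a trivalent samarium enolate located at C6 (Reformatsky-type enolate generation), which adds to the strained, highly electrophilic cyclobutanone C5 from its free face anti to the C1–C3 bridge in a seven-membered aldol ring closure, so that C5 can take only the configuration drawn.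

Step 13
Reactants: 18 tricyclic β-hydroxy ketone
Product: 19 C5 methyl oxalate of 18
Conditions: ClC(O)CO2Me (3 equiv), pyridine, 4-(dimethylamino)pyridine (0.5 equiv), CH2Cl2, 0 °C → rt
Reagents that add atoms: methyl chlorooxoacetate, COC(=O)C(=O)Cl
Why: The small, very electrophilic oxalyl monoester chloride acylates the only free hydroxyl, the hindered tertiary C5–OH, under non-basic conditions that do not trigger retro-aldol cleavage.

Step 14
Reactants: 19 C5 methyl oxalate
Product: 20 C5-deoxy tricycle (C5–H; C1 triethylsilyloxy; C9 TBS ether; C7 ketone; C3 methylidene)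
Conditions: Bu3SnH (3 equiv), 2,2'-azobis(2-methylpropionitrile) (0.2 equiv), toluene, 110 °C
Reagents that add atoms: none
Why: Radical deoxygenation of a tertiary alkyl methyl oxalate with Bu3SnH (Barton-type chain): the bridgehead C5 radical can neither eliminate nor open the cyclobutane, the C7 acyl group lies anti to the radical lobe so no 1,2-acyl shift is possible, and hydrogen can arrive only on the face of the C1–C3 bridge, which gives C5–H as in the target.

Step 15
Reactants: 20 C5-deoxy tricycle
Product: 21 C1 alcohol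
Conditions: pyridinium p-toluenesulfonate (0.2 equiv), MeOH/CH2Cl2, 0 °C
Reagents that add atoms: none
Why: Mild acid methanolysis removes the triethylsilyl ether selectively, since the secondary TBS ether next to the quaternary C10 is far slower to cleave.

Step 16
Reactants: 21 C1 alcohol
Product: 23 enone (C1 ketone conjugated with C2=C3; C9 TBS ether; C7 ketone), via β,γ-unsaturated ketone 22 (not isolated)
Conditions: Dess–Martin periodinane, NaHCO3, CH2Cl2, rt; then 1,8-diazabicyclo[5.4.0]undec-7-ene (0.2 equiv), 0 °C → rt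
Reagents that add atoms: none
Why: Dess–Martin oxidation of the only free alcohol gives the β,γ-unsaturated ketone, and catalytic amidine base moves the exocyclic alkene into conjugation through the C1–C3 dienolate (thermodynamic enone formation), while the α-carbon C11 is a bridgehead and cannot epimerise.

Step 17
Reactants: 23 enone
Product: 24 C9 alcohol (β-hydroxy ketone)
Conditions: HF·pyridine, pyridine, THF, 0 °C → rt
Reagents that add atoms: none
Why: Buffered fluoride cleaves the TBS ether without base, so the resulting β-hydroxy ketone is not exposed to retro-aldol or elimination conditions.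

Step 18
Reactants: 24 C9 alcohol
Product: 25 C7 (R) alcohol with C9 pent-4-enoate
Conditions: pent-4-enal (6 equiv), SmI2 (0.3 equiv), THF, −10 °C
Reagents that add atoms: pent-4-enal, C=CCCC=O
Why: Evans–Tishchenko reduction: the aldehyde adds to the C9 oxygen and its formyl hydrogen is delivered within a samarium-bridged six-membered array to the C7 carbonyl on the face of the C9 oxygen, which gives the 1,3-anti alcohol (C7 R) and leaves C9 as a pentenoate, so the two oxygens are told apart in the same step.

Step 19
Reactants: 26 (2E)-2-methylbut-2-en-1-ol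
Product: 27 [(2R,3R)-2,3-dimethyloxiran-2-yl]methanol
Conditions: Ti(OiPr)4 (10 mol%), D-(−)-diethyl tartrate (12 mol%), tBuOOH, 4 Å molecular sieves, CH2Cl2, −20 °C
Reagents that add atoms: tert-butyl hydroperoxide, CC(C)(C)OO
Why: Sharpless asymmetric epoxidation of a primary E allylic alcohol; with D-(−)-diethyl tartrate oxygen is delivered to the face that gives the 2R,3R epoxy alcohol, the mirror image of the 2S,3S product known from the L-(+) ester for E allylic alcohols.

Step 20
Reactants: 27 [(2R,3R)-2,3-dimethyloxiran-2-yl]methanol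
Product: 28 (2S,3R)-2,3-dimethyloxirane-2-carboxylic acid
Conditions: RuCl3·xH2O (2 mol%), NaIO4, MeCN/CCl4/H2O, rt
Reagents that add atoms: water, O
Why: Catalytic RuO4 (from RuCl3 and NaIO4) oxidises the primary alcohol to the acid without touching the trisubstituted epoxide; the stereocentres are unchanged and only the descriptor at C2 becomes S because of the new priority of the carboxyl group.

Step 21
Reactants: 28 (2S,3R)-2,3-dimethyloxirane-2-carboxylic acid; 25 C7 (R) alcohol with C9 pent-4-enoate
Product: 30 C7 (2S,3R)-2,3-dimethyloxirane-2-carboxylate with C9 pent-4-enoate, via mixed anhydride 29 (not isolated)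
Conditions: 28, 2,4,6-trichlorobenzoyl chloride, Et3N, toluene, rt; then 25, 4-(dimethylamino)pyridine, toluene, rt → 40 °C
Reagents that add atoms: none
Why: Yamaguchi esterification: the mixed 2,4,6-trichlorobenzoic anhydride 29 acylates the hindered but only free hydroxyl (C7) under nucleophilic catalysis, with no change at any stereocentre.

Step 22
Reactants: 30 C7 epoxy ester with C9 pent-4-enoate
Product: 31 C9 alcohol with C7 epoxy ester
Conditions: N-iodosuccinimide (2 equiv), THF/H2O 5:1, 0 °C → rt; aq. Na2S2O3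
Reagents that add atoms: none
Why: Iodonium activation of the terminal alkene lets the pentenoate carbonyl close a five-membered ring (iodolactonisation) and water then releases the C9 alcohol, a cleavage that cannot touch the epoxy ester, which has no pendant alkene, or the electron-poor enone.

Step 23
Reactants: 32 angelic acid [(2Z)-2-methylbut-2-enoic acid]; 31 C9 alcohol with C7 epoxy ester
Product: 34 target CNP0149458.1, via angelic mixed anhydride 33 (not isolated)
Conditions: 32, 2,4,6-trichlorobenzoyl chloride, Et3N, toluene, rt; then 31, toluene, 75 °C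
Reagents that add atoms: none
Why: Esterification through the mixed 2,4,6-trichlorobenzoic anhydride in the absence of a nucleophilic catalyst is the established way to transfer an angeloyl group without Z to E isomerisation, and the only free hydroxyl is C9.

Compound list
1 | 2,2-dimethoxyacetaldehyde | COC(OC)C=O | starting material
2 | 2-(triphenyl-λ5-phosphanylidene)propanal | CC(C=O)=P(c1ccccc1)(c1ccccc1)c1ccccc1 | starting material
3 | (2E)-4,4-dimethoxy-2-methylbut-2-enal | COC(OC)/C=C(\C)C=O | intermediate
4 | 3-hydroxy-3-methylbutan-2-one | CC(=O)C(C)(C)O | starting material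
5 | 2-methyl-3-oxobutan-2-yl benzoate | CC(=O)C(C)(C)OC(=O)c1ccccc1 | intermediate
6 | (5R,6E)-5-hydroxy-8,8-dimethoxy-2,6-dimethyl-3-oxooct-6-en-2-yl benzoate | COC(OC)/C=C(\C)[C@H](O)CC(=O)C(C)(C)OC(=O)c1ccccc1 | intermediate
7 | (5R,6E)-5-[(tert-butyldimethylsilyl)oxy]-8,8-dimethoxy-2,6-dimethyl-3-oxooct-6-en-2-yl benzoate | COC(OC)/C=C(\C)[C@H](O[Si](C)(C)C(C)(C)C)CC(=O)C(C)(C)OC(=O)c1ccccc1 | intermediate
8 | (5R,6E)-5-[(tert-butyldimethylsilyl)oxy]-2,6-dimethyl-3,8-dioxooct-6-en-2-yl benzoate | O=C/C=C(\C)[C@H](O[Si](C)(C)C(C)(C)C)CC(=O)C(C)(C)OC(=O)c1ccccc1 | intermediate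
9 | methyl 3-methylbut-2-enoate | CC(C)=CC(=O)OC | starting material
10 | tert-butyl[(1-methoxy-3-methylbuta-1,3-dien-1-yl)oxy]dimethylsilane (ketene acetal geometry not defined) | C=C(C)C=C(OC)O[Si](C)(C)C(C)(C)C | intermediate
11 | methyl (2E,5S,6E,8R)-11-(benzoyloxy)-8-[(tert-butyldimethylsilyl)oxy]-5-hydroxy-3,7,11-trimethyl-10-oxododeca-2,6-dienoate | COC(=O)/C=C(\C)C[C@H](O)/C=C(\C)[C@H](O[Si](C)(C)C(C)(C)C)CC(=O)C(C)(C)OC(=O)c1ccccc1 | intermediate
12 | methyl (2E,5S,6E,8R)-11-(benzoyloxy)-8-[(tert-butyldimethylsilyl)oxy]-3,7,11-trimethyl-10-oxo-5-[(triethylsilyl)oxy]dodeca-2,6-dienoate | COC(=O)/C=C(\C)C[C@H](O[Si](CC)(CC)CC)/C=C(\C)[C@H](O[Si](C)(C)C(C)(C)C)CC(=O)C(C)(C)OC(=O)c1ccccc1 | intermediate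
13 | (2E,5S,6E,8R)-11-(benzoyloxy)-8-[(tert-butyldimethylsilyl)oxy]-3,7,11-trimethyl-10-oxo-5-[(triethylsilyl)oxy]dodeca-2,6-dienoic acid | OC(=O)/C=C(\C)C[C@H](O[Si](CC)(CC)CC)/C=C(\C)[C@H](O[Si](C)(C)C(C)(C)C)CC(=O)C(C)(C)OC(=O)c1ccccc1 | intermediate
14 | (2E,5S,6E,8R)-11-(benzoyloxy)-8-[(tert-butyldimethylsilyl)oxy]-3,7,11-trimethyl-10-oxo-5-[(triethylsilyl)oxy]dodeca-2,6-dienoyl chloride (key-step precursor; acyl carbon = C5, C1 S, C9 R) | ClC(=O)/C=C(\C)C[C@H](O[Si](CC)(CC)CC)/C=C(\C)[C@H](O[Si](C)(C)C(C)(C)C)CC(=O)C(C)(C)OC(=O)c1ccccc1 | intermediate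
15 | vinylketene (5S,6E,8R)-11-(benzoyloxy)-8-[(tert-butyldimethylsilyl)oxy]-7,11-dimethyl-3-methylidene-5-[(triethylsilyl)oxy]dodeca-1,6-diene-1,10-dione | O=C=CC(=C)C[C@H](O[Si](CC)(CC)CC)/C=C(\C)[C@H](O[Si](C)(C)C(C)(C)C)CC(=O)C(C)(C)OC(=O)c1ccccc1 | intermediate (not isolated)
16 | 7-methyl-2-methylidene-4-[(triethylsilyl)oxy]bicyclo[3.1.1]heptan-6-one carrying on C7 (label C10) the (1R)-4-(benzoyloxy)-1-[(tert-butyldimethylsilyl)oxy]-4-methyl-3-oxopentyl chain; labels: C5 ketone, C1 (S) silyloxy next to the C5 bridge, C10 methyl on the side of the C1–C3 bridge, C4, C10, C11 as in the target (key-step product) | O=C1[C@H]2[C@@H](O[Si](CC)(CC)CC)CC(=C)[C@@H]1[C@@]2(C)[C@H](O[Si](C)(C)C(C)(C)C)CC(=O)C(C)(C)OC(=O)c1ccccc1 | intermediate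
17 | trivalent samarium enolate of 16 (C6=C7 enolate after loss of benzoate, I2Sm–O on C7) | O=C1[C@H]2[C@@H](O[Si](CC)(CC)CC)CC(=C)[C@@H]1[C@@]2(C)[C@H](O[Si](C)(C)C(C)(C)C)CC(O[Sm](I)I)=C(C)C | intermediate (not isolated)
18 | tricyclic β-hydroxy ketone: ring system of the target with tertiary C5–OH on the side of the C1–C3 bridge, C7 ketone, C6 gem-dimethyl, C9 (R) TBS ether, C1 (S) triethylsilyl ether, exocyclic C3=CH2 | CC(C)(C)[Si](C)(C)O[C@@H]1CC(=O)C(C)(C)[C@]2(O)[C@H]3[C@@H](O[Si](CC)(CC)CC)CC(=C)[C@@H]2[C@]31C | intermediate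
19 | C5 methyl oxalate of 18 | CC(C)(C)[Si](C)(C)O[C@@H]1CC(=O)C(C)(C)[C@]2(OC(=O)C(=O)OC)[C@H]3[C@@H](O[Si](CC)(CC)CC)CC(=C)[C@@H]2[C@]31C | intermediate
20 | C5-deoxy tricycle: C5–H (S, as in the target), otherwise as 18 | CC(C)(C)[Si](C)(C)O[C@@H]1CC(=O)C(C)(C)[C@@H]2[C@H]3[C@@H](O[Si](CC)(CC)CC)CC(=C)[C@@H]2[C@]31C | intermediate
21 | C1 alcohol: 20 without the triethylsilyl group | CC(C)(C)[Si](C)(C)O[C@@H]1CC(=O)C(C)(C)[C@@H]2[C@H]3[C@@H](O)CC(=C)[C@@H]2[C@]31C | intermediate
22 | β,γ-unsaturated ketone: C1 ketone, exocyclic C3=CH2, C7 ketone, C9 TBS ether | CC(C)(C)[Si](C)(C)O[C@@H]1CC(=O)C(C)(C)[C@@H]2[C@H]3C(=O)CC(=C)[C@@H]2[C@]31C | intermediate (not isolated)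
23 | enone: C1 ketone conjugated with C2=C3 (C3 methyl), C7 ketone, C9 (R) TBS ether | CC(C)(C)[Si](C)(C)O[C@@H]1CC(=O)C(C)(C)[C@@H]2[C@H]3C(=O)C=C(C)[C@@H]2[C@]31C | intermediate
24 | C9 (R) alcohol of 23 (β-hydroxy ketone) | O[C@@H]1CC(=O)C(C)(C)[C@@H]2[C@H]3C(=O)C=C(C)[C@@H]2[C@]31C | intermediate
25 | C7 (R) alcohol with C9 (R) pent-4-enoate | C=CCCC(=O)O[C@@H]1C[C@@H](O)C(C)(C)[C@@H]2[C@H]3C(=O)C=C(C)[C@@H]2[C@]31C | intermediate
26 | (2E)-2-methylbut-2-en-1-ol | C/C=C(\C)CO | starting material
27 | [(2R,3R)-2,3-dimethyloxiran-2-yl]methanol | OC[C@@]1(C)O[C@@H]1C | intermediate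
28 | (2S,3R)-2,3-dimethyloxirane-2-carboxylic acid | OC(=O)[C@@]1(C)O[C@@H]1C | intermediate
29 | (2S,3R)-2,3-dimethyloxirane-2-carboxylic 2,4,6-trichlorobenzoic anhydride | Clc1cc(Cl)c(C(=O)OC(=O)[C@@]2(C)O[C@@H]2C)c(Cl)c1 | intermediate (not isolated)
30 | C7 (2S,3R)-2,3-dimethyloxirane-2-carboxylate with C9 pent-4-enoate | C=CCCC(=O)O[C@@H]1C[C@@H](OC(=O)[C@@]2(C)O[C@@H]2C)C(C)(C)[C@@H]2[C@H]3C(=O)C=C(C)[C@@H]2[C@]31C | intermediate
31 | C9 (R) alcohol with C7 (2S,3R)-2,3-dimethyloxirane-2-carboxylate | O[C@@H]1C[C@@H](OC(=O)[C@@]2(C)O[C@@H]2C)C(C)(C)[C@@H]2[C@H]3C(=O)C=C(C)[C@@H]2[C@]31C | intermediate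
32 | angelic acid, (2Z)-2-methylbut-2-enoic acid | C/C=C(/C)C(=O)O | starting material
33 | (2Z)-2-methylbut-2-enoic 2,4,6-trichlorobenzoic anhydride | C/C=C(/C)C(=O)OC(=O)c1c(Cl)cc(Cl)cc1Cl | intermediate (not isolated)
34 | CNP0149458.1: (1R,2S,4R,6R,7R,8R)-3,3,7,11-tetramethyl-6-{[(2Z)-2-methylbut-2-enoyl]oxy}-9-oxotricyclo[5.4.0.0(2,8)]undec-10-en-4-yl (2S,3R)-2,3-dimethyloxirane-2-carboxylate | C/C=C(/C)C(=O)O[C@@H]1C[C@@H](OC(=O)[C@@]2(C)O[C@@H]2C)C(C)(C)[C@@H]2[C@H]3C(=O)C=C(C)[C@@H]2[C@]31C | target

Total step count: 23. Longest linear sequence: 19 steps (1, 3–5, 7–18, 21–23).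

Steps most likely to fail

Step 11. The alkene is flanked by two allylic silyloxy carbons and may add to the ketene too slowly, so that ketene dimerisation or base-induced loss of the C9 silyloxy group (β to the C7 ketone) takes over; the opposing C9 bias may also erode face selection. Fallback: the fallback sets out from acid chloride 14, which with dimethylamine gives the N,N-dimethylamide F1. Activation with (CF3SO2)2O and 2,4,6-trimethylpyridine in refluxing 1,2-dichloroethane generates the more electrophilic vinylketeniminium ion. Its intramolecular (2+2) cycloaddition forms the same two bonds under the same tether and C1 control and gives the cyclobutaniminium triflate F2. Aqueous NaHCO3 hydrolysis returns to the route at 16.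

Step 12. The samarium enolate may be protonated, or the cyclobutanone reduced, faster than the seven-membered aldol closure occurs, or the aldolate may revert by retro-aldol cleavage before work-up. Fallback: the fallback sets out from 16, where SmI2 in the presence of Me3SiCl traps the C6 enolate as the trimethylsilyl enol ether F3. A Lewis-acid Mukaiyama aldol reaction (TiCl4, CH2Cl2, −78 °C) then closes C5–C6 irreversibly and returns to the route at 18 after aqueous work-up.

Step 23. Acylation of the hindered C9 hydroxyl may be so slow that the angeloyl group isomerises to the E (tigloyl) ester or that the forcing conditions open the epoxide. Fallback: the fallback sets out from 31, which is esterified with 2-[bis(2,2,2-trifluoroethoxy)phosphoryl]propanoic acid (N,N'-dicyclohexylcarbodiimide, 4-(dimethylamino)pyridine) to the phosphonate ester F4. Still–Gennari olefination with acetaldehyde (KN(SiMe3)2, 18-crown-6, THF, −78 °C) builds the Z double bond in place and returns to the route at 34.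

Further compounds
F1 | step 11 | (2E,5S,6E,8R)-11-(benzoyloxy)-8-[(tert-butyldimethylsilyl)oxy]-N,N,3,7,11-pentamethyl-10-oxo-5-[(triethylsilyl)oxy]dodeca-2,6-dienamide | CN(C)C(=O)/C=C(\C)C[C@H](O[Si](CC)(CC)CC)/C=C(\C)[C@H](O[Si](C)(C)C(C)(C)C)CC(=O)C(C)(C)OC(=O)c1ccccc1
F2 | step 11 | N,N-dimethyliminium triflate of 16 (C5=N+Me2 in place of the C5 ketone) | C[N+](C)=C1[C@H]2[C@@H](O[Si](CC)(CC)CC)CC(=C)[C@@H]1[C@@]2(C)[C@H](O[Si](C)(C)C(C)(C)C)CC(=O)C(C)(C)OC(=O)c1ccccc1.[O-]S(=O)(=O)C(F)(F)F
F3 | step 12 | trimethylsilyl enol ether of the debenzoylated ketone (C6=C7, Me3SiO on C7) | O=C1[C@H]2[C@@H](O[Si](CC)(CC)CC)CC(=C)[C@@H]1[C@@]2(C)[C@H](O[Si](C)(C)C(C)(C)C)CC(O[Si](C)(C)C)=C(C)C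
F4 | step 23 | C9 2-[bis(2,2,2-trifluoroethoxy)phosphoryl]propanoate of 31 (both epimers at the phosphonate carbon) | CC(C(=O)O[C@@H]1C[C@@H](OC(=O)[C@@]2(C)O[C@@H]2C)C(C)(C)[C@@H]2[C@H]3C(=O)C=C(C)[C@@H]2[C@]31C)P(=O)(OCC(F)(F)F)OCC(F)(F)F
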